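The route rests on cutting the O1–C6 bond of the 1,2-dioxane (ring atoms O1, O2, C3–C6; C1 is the ester carbon). C6 carries no hydrogen: it is bonded to O1, a methyl group, C5 and C7, so its configuration has to be set by a stereospecific C–O bond formation. Acid-promoted attack of a C3 hydroperoxide on the tertiary carbon of a glycidol-derived 2-alkyl-2-methyloxirane does this in one operation: it closes the dioxane, inverts C6 and releases C7 as a hydroxymethyl group. The precursor is an open chain with the C3 OOH, the C2 methyl, a vinyl group standing for C1, and the oxirane. The C8–C18 chain is attached afterwards by Wittig reactions and diimide.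

Key step: step 10

Remark: atoms are numbered from the ester carbon (C1) along the chain to the isopropylidene carbon (C18). (S)-2-Methylglycidol, monomethyl (R)-3-methylglutarate and (−)-B-methoxydiisopinocampheylborane are assumed to be commercial in high enantiomeric purity. Reagents that only mediate a step stand in its Conditions and carry no compound number. Peroxidic intermediates would be handled in solution, on small scale and behind a shield.

Step 1
Reactants: 1 (S)-2-methylglycidol
Product: 2 (R)-(2-methyloxiran-2-yl)methyl 4-methylbenzenesulfonate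
Conditions: TsCl, Et3N, DMAP (cat.), CH2Cl2, 0 °C
Reagents that add atoms: p-toluenesulfonyl chloride, Cc1ccc(cc1)S(Cl)(=O)=O
Why: Ordinary O-sulfonylation of a primary alcohol; the stereocentre is untouched (the descriptor changes only because CH2OTs now outranks the ring CH2).

Step 2
Reactants: 2 (R)-(2-methyloxiran-2-yl)methyl 4-methylbenzenesulfonate; 3 allylmagnesium bromide
Product: 4 (R)-2-hydroxy-2-methylhex-5-en-1-yl 4-methylbenzenesulfonate
Conditions: CuI (10 mol%), THF, −40 °C; aq. NH4Cl
Reagents that add atoms: none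
Why: Copper-catalysed Grignard opening of the oxirane at its unsubstituted CH2 (SN2); the neopentyl-type tosylate is inert in the cold and the carbinol carbon keeps its configuration.

Step 3
Reactants: 4 (R)-2-hydroxy-2-methylhex-5-en-1-yl 4-methylbenzenesulfonate
Product: 5 (R)-2-methyl-2-[(triethylsilyl)oxy]hex-5-en-1-yl 4-methylbenzenesulfonate
Conditions: Et3SiOTf, 2,6-lutidine, CH2Cl2, −78 → 0 °C
Reagents that add atoms: triethylsilyl trifluoromethanesulfonate, CC[Si](CC)(CC)OS(=O)(=O)C(F)(F)F
Why: Silylation of a tertiary alcohol with a silyl triflate and a hindered base; it masks the hydroxyl that would otherwise form a lactol with the aldehyde made next.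

Step 4
Reactants: 5 (R)-2-methyl-2-[(triethylsilyl)oxy]hex-5-en-1-yl 4-methylbenzenesulfonate
Product: 7 (R)-2-methyl-5-oxo-2-[(triethylsilyl)oxy]pentyl 4-methylbenzenesulfonate, via ozonide 6 (not isolated)
Conditions: O3, CH2Cl2, −78 °C; then Me2S, −78 °C → rt
Reagents that add atoms: ozone, [O-][O+]=O
Why: Ozonolysis with reductive work-up (Criegee mechanism) cleaves the only alkene to the aldehyde; silyl ether, sulfonate and stereocentre are not touched.

Step 5
Reactants: 7 (R)-2-methyl-5-oxo-2-[(triethylsilyl)oxy]pentyl 4-methylbenzenesulfonate; 8 (E)-but-2-ene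
Product: 11 (2R,5R,6S)-5-hydroxy-2,6-dimethyl-2-[(triethylsilyl)oxy]oct-7-en-1-yl 4-methylbenzenesulfonate, via (E)-crotylpotassium 9 (not isolated), via crotylborane 10 (not isolated)
Conditions: 8, KOt-Bu, n-BuLi, THF, −78 → −45 °C; (−)-B-methoxydiisopinocampheylborane, −78 °C; BF3·OEt2; then 7, −78 °C; NaBO3·4H2O, THF/H2O, rt
Reagents that add atoms: none
Why: Brown asymmetric crotylboration: the (E)-crotylborane from the (+)-α-pinene-derived borane should add through a chair transition state to the Si face of the aldehyde, so reagent control sets both new centres as the anti (5R,6S) pair.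

Step 6
Reactants: 12 2,3-dimethylbut-2-ene
Product: 13 2-methoxypropan-2-yl hydroperoxide
Conditions: O3, CH2Cl2/MeOH, −78 °C; N2 purge; kept as a cold CH2Cl2 solution
Reagents that add atoms: ozone, [O-][O+]=O; methanol, CO
Why: Criegee ozonolysis in methanol: the acetone O-oxide from the symmetrical alkene is trapped by methanol as the α-methoxy hydroperoxide.

Step 7
Reactants: 11 (2R,5R,6S)-5-hydroxy-2,6-dimethyl-2-[(triethylsilyl)oxy]oct-7-en-1-yl 4-methylbenzenesulfonate; 13 2-methoxypropan-2-yl hydroperoxide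
Product: 15 (2R,5S,6S)-5-[(2-methoxypropan-2-yl)peroxy]-2,6-dimethyl-2-[(triethylsilyl)oxy]oct-7-en-1-yl 4-methylbenzenesulfonate, via triflate 14 (not isolated)
Conditions: Tf2O, 2,6-lutidine, CH2Cl2, −78 °C; then added to 13 + KOt-Bu, THF, −78 → 0 °C
Reagents that add atoms: none
Why: Triflation, then SN2 alkylation of the mono-protected hydrogen peroxide (a weakly basic α-nucleophile) should invert the carbinol carbon (target C3); the neopentyl tosylate cannot compete.

Step 8
Reactants: 15 (2R,5S,6S)-5-[(2-methoxypropan-2-yl)peroxy]-2,6-dimethyl-2-[(triethylsilyl)oxy]oct-7-en-1-yl 4-methylbenzenesulfonate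
Product: 16 (2R,5S,6S)-5-hydroperoxy-2-hydroxy-2,6-dimethyloct-7-en-1-yl 4-methylbenzenesulfonate
Conditions: camphorsulfonic acid (cat.), MeOH, 0 °C → rt
Reagents that add atoms: none
Why: Acid-catalysed methanolysis (transketalisation and desilylation) frees the hydroperoxide and the tertiary alcohol together; no oxirane is present yet, so the acid has nothing to damage.

Step 9
Reactants: 16 (2R,5S,6S)-5-hydroperoxy-2-hydroxy-2,6-dimethyloct-7-en-1-yl 4-methylbenzenesulfonate
Product: 17 (2R)-2-[(3S,4S)-3-hydroperoxy-4-methylhex-5-en-1-yl]-2-methyloxirane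
Conditions: K2CO3, MeOH, 0 °C → rt; pH 7 buffer work-up; used without chromatography
Reagents that add atoms: none
Why: Intramolecular Williamson etherification (3-exo-tet) of the tertiary alkoxide onto the neighbouring primary tosylate; no bond to the quaternary carbon breaks, and the hydroperoxide salt stands by because a seven-membered closure at a neopentyl carbon is slow.

Step 10
Reactants: 17 (2R)-2-[(3S,4S)-3-hydroperoxy-4-methylhex-5-en-1-yl]-2-methyloxirane
Product: 18 [(3S,6S)-6-[(2S)-but-3-en-2-yl]-3-methyl-1,2-dioxan-3-yl]methanol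
Conditions: camphorsulfonic acid (10 mol%), CH2Cl2, 0 °C → rt
Reagents that add atoms: none
Why: Protonation of the oxirane oxygen lets the terminal oxygen of the C3 hydroperoxide attack the tertiary carbon C6 from the side opposite the departing oxygen (borderline SN2), so O1–C6 forms with inversion and the former oxirane CH2 becomes the C7 carbinol. The closest known reaction type is the acid-catalysed intramolecular opening of epoxides and oxetanes by hydroperoxides to give 1,2-dioxanes and 1,2-dioxolanes. The 1,2-dioxane closes in the 6-exo-tet mode. The new stereocentre C6 is controlled only by the configuration of the oxirane carbon, which comes unchanged from the glycidol, through this backside attack; C2 and C3 are spectators. The step needs attack at C6 and not at C7 (7-endo), and substitution before ionisation or a 1,2-hydride shift. The tertiary carbon bears most of the positive charge, the six-membered exo transition state is favoured, and a non-nucleophilic acid in an aprotic solvent at low temperature offers no competing nucleophile.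

Step 11
Reactants: 18 [(3S,6S)-6-[(2S)-but-3-en-2-yl]-3-methyl-1,2-dioxan-3-yl]methanol
Product: 20 (2R)-2-[(3S,6S)-6-(hydroxymethyl)-6-methyl-1,2-dioxan-3-yl]propanoic acid, via aldehyde 19 (not isolated)
Conditions: O3, MeCN/H2O, 0 °C; N2 purge; then NaClO2, NaH2PO4, DMSO, 0 °C → rt
Reagents that add atoms: ozone, [O-][O+]=O; water, O; sodium chlorite, [Na+].[O-]Cl=O
Why: Ozonolysis in wet acetonitrile gives the aldehyde directly (water traps the carbonyl oxide) and Pinnick oxidation in the same flask gives the acid without base, so C2 next to the β-peroxy carbon should neither epimerise nor eliminate.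

Step 12
Reactants: 20 (2R)-2-[(3S,6S)-6-(hydroxymethyl)-6-methyl-1,2-dioxan-3-yl]propanoic acid
Product: 21 methyl (2R)-2-[(3S,6S)-6-(hydroxymethyl)-6-methyl-1,2-dioxan-3-yl]propanoate
Conditions: Me3SiCHN2, toluene/MeOH, 0 °C
Reagents that add atoms: (trimethylsilyl)diazomethane, C[Si](C)(C)C=[N+]=[N-]
Why: Neutral O-methylation of the carboxylic acid by the diazoalkane; primary alcohol and peroxide do not react.

Step 13
Reactants: 21 methyl (2R)-2-[(3S,6S)-6-(hydroxymethyl)-6-methyl-1,2-dioxan-3-yl]propanoate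
Product: 22 methyl (2R)-2-[(3S,6S)-6-formyl-6-methyl-1,2-dioxan-3-yl]propanoate
Conditions: Dess–Martin periodinane, NaHCO3, CH2Cl2, 0 °C → rt
Reagents that add atoms: none
Why: Dess–Martin oxidation of the primary alcohol to the non-enolisable α-peroxy aldehyde under buffered, non-basic conditions.

Step 14
Reactants: 4 (R)-2-hydroxy-2-methylhex-5-en-1-yl 4-methylbenzenesulfonate; 23 2-methylbut-2-ene
Product: 24 (R)-2-hydroxy-2,6-dimethylhept-5-en-1-yl 4-methylbenzenesulfonate
Conditions: second-generation Grubbs catalyst, RuCl2(=CHPh)(PCy3)(H2IMes) (3 mol%), 23 in excess, CH2Cl2, 40 °C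
Reagents that add atoms: none
Why: Olefin cross-metathesis of the terminal alkene with excess 2-methylbut-2-ene installs the isopropylidene end (C17=C18); alcohol and sulfonate are tolerated.

Step 15
Reactants: 24 (R)-2-hydroxy-2,6-dimethylhept-5-en-1-yl 4-methylbenzenesulfonate
Product: 25 (R)-2-methyl-2-(4-methylpent-3-en-1-yl)oxirane
Conditions: K2CO3, MeOH, 0 °C → rt
Reagents that add atoms: none
Why: Intramolecular Williamson closure (3-exo-tet) gives the 2,2-disubstituted oxirane with the quaternary carbon unchanged.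

Step 16
Reactants: 25 (R)-2-methyl-2-(4-methylpent-3-en-1-yl)oxirane; 26 hydrogen peroxide
Product: 27 (S)-2-hydroperoxy-2,6-dimethylhept-5-en-1-ol
Conditions: 26 as a dried ethereal solution (excess), Yb(OTf)3 (10 mol%), Et2O, −20 → 0 °C
Reagents that add atoms: none
Why: Acid-catalysed perhydrolysis of a 2,2-disubstituted epoxide: excess hydrogen peroxide attacks the activated tertiary carbon from the rear, so C14 should form with inversion (the intermolecular counterpart of step 10); without a peroxo-metal catalyst the alkene is not oxidised.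

Step 17
Reactants: 27 (S)-2-hydroperoxy-2,6-dimethylhept-5-en-1-ol
Product: 28 (S)-2-[(2-methoxypropan-2-yl)peroxy]-2,6-dimethylhept-5-en-1-ol
Conditions: 2-methoxypropene (slight excess), PPTS (cat.), CH2Cl2, −20 °C; Et3N quench
Reagents that add atoms: 2-methoxypropene, COC(C)=C
Why: Acid-catalysed addition of the hydroperoxide to the enol ether (peroxyketal formation); the hydroperoxide is the better nucleophile than the neopentyl alcohol, and any O-bound mixed ketal is far more labile and reverts on work-up.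

Step 18
Reactants: 28 (S)-2-[(2-methoxypropan-2-yl)peroxy]-2,6-dimethylhept-5-en-1-ol
Product: 29 (S)-2-[(2-methoxypropan-2-yl)peroxy]-2,6-dimethylhept-5-enal
Conditions: Dess–Martin periodinane, pyridine, CH2Cl2, 0 °C → rt
Reagents that add atoms: none
Why: Dess–Martin oxidation to the non-enolisable α-peroxy aldehyde; the pyridine buffer protects the peroxyketal.

Step 19
Reactants: 30 (3R)-5-methoxy-3-methyl-5-oxopentanoic acid [monomethyl (R)-3-methylglutarate]
Product: 31 methyl (3R)-5-hydroxy-3-methylpentanoate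
Conditions: BH3·SMe2, THF, −10 °C → rt; MeOH quench; used at once
Reagents that add atoms: none
Why: Borane reduces the carboxylic acid chemoselectively beside the methyl ester and so differentiates the two arms of the glutarate; the stereocentre is not involved.

Step 20
Reactants: 31 methyl (3R)-5-hydroxy-3-methylpentanoate
Product: 32 methyl (3S)-5-iodo-3-methylpentanoate
Conditions: I2, PPh3, imidazole, CH2Cl2, 0 °C → rt
Reagents that add atoms: iodine, [I][I]
Why: Appel-type iodination of the primary alcohol, done at once to forestall lactonisation (the descriptor changes by priority only).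

Step 21
Reactants: 32 methyl (3S)-5-iodo-3-methylpentanoate
Product: 33 [(3S)-5-methoxy-3-methyl-5-oxopentyl]triphenylphosphonium iodide
Conditions: PPh3, MeCN, 80 °C
Reagents that add atoms: triphenylphosphine, c1ccc(cc1)P(c1ccccc1)c1ccccc1
Why: SN2 quaternisation of the phosphine by the primary iodide.

Step 22
Reactants: 33 [(3S)-5-methoxy-3-methyl-5-oxopentyl]triphenylphosphonium iodide; 29 (S)-2-[(2-methoxypropan-2-yl)peroxy]-2,6-dimethylhept-5-enal
Product: 35 methyl (3R,5Z,7S)-7-[(2-methoxypropan-2-yl)peroxy]-3,7,11-trimethyldodeca-5,10-dienoate, via ylide 34 (not isolated)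
Conditions: NaN(SiMe3)2 (1.0 equiv), THF, −78 °C; then 29, −78 → 0 °C
Reagents that add atoms: none
Why: Salt-free Wittig reaction of the non-stabilised ylide with the α-peroxy aldehyde forms C12=C13, expected as the Z-alkene; the ylide is less basic than an ester enolate and the doubly tertiary peroxyketal is not attacked in the cold.

Step 23
Reactants: 35 methyl (3R,5Z,7S)-7-[(2-methoxypropan-2-yl)peroxy]-3,7,11-trimethyldodeca-5,10-dienoate
Product: 36 (3R,5Z,7S)-7-[(2-methoxypropan-2-yl)peroxy]-3,7,11-trimethyldodeca-5,10-dien-1-ol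
Conditions: i-Bu2AlH, CH2Cl2, −78 → −40 °C; aq. potassium sodium tartrate
Reagents that add atoms: none
Why: Hydride reduction of the ester to the primary alcohol; a peroxide flanked by two tertiary carbons is inert to the aluminium hydride at low temperature.

Step 24
Reactants: 36 (3R,5Z,7S)-7-[(2-methoxypropan-2-yl)peroxy]-3,7,11-trimethyldodeca-5,10-dien-1-ol
Product: 37 (3R,5Z,7S)-1-iodo-7-[(2-methoxypropan-2-yl)peroxy]-3,7,11-trimethyldodeca-5,10-diene
Conditions: I2, PPh3, imidazole, CH2Cl2, 0 °C
Reagents that add atoms: iodine, [I][I]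
Why: Appel-type iodination under imidazole buffer; the phosphine is consumed at once by iodine and should not reduce the hindered peroxide.

Step 25
Reactants: 37 (3R,5Z,7S)-1-iodo-7-[(2-methoxypropan-2-yl)peroxy]-3,7,11-trimethyldodeca-5,10-diene
Product: 38 [(3R,5Z,7S)-7-[(2-methoxypropan-2-yl)peroxy]-3,7,11-trimethyldodeca-5,10-dien-1-yl]triphenylphosphonium iodide
Conditions: PPh3, i-Pr2NEt (cat.), MeCN, 60 °C, dark
Reagents that add atoms: triphenylphosphine, c1ccc(cc1)P(c1ccccc1)c1ccccc1
Why: SN2 quaternisation of the phosphine; peroxides with two tertiary carbons are not deoxygenated by it at this temperature, and the amine keeps the medium acid-free.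

Step 26
Reactants: 38 [(3R,5Z,7S)-7-[(2-methoxypropan-2-yl)peroxy]-3,7,11-trimethyldodeca-5,10-dien-1-yl]triphenylphosphonium iodide; 22 methyl (2R)-2-[(3S,6S)-6-formyl-6-methyl-1,2-dioxan-3-yl]propanoate
Product: 40 methyl (2R)-2-[(3S,6S)-6-methyl-6-[(1Z,6Z)-8-[(2-methoxypropan-2-yl)peroxy]-4,8,12-trimethyltrideca-1,6,11-trien-1-yl]-1,2-dioxan-3-yl]propanoate (7Z,12Z-triene; C10 and C14 as in the target), via ylide 39 (not isolated)
Conditions: NaN(SiMe3)2 (0.95 equiv), THF, −78 °C; then 22, −78 → −20 °C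
Reagents that add atoms: none
Why: Wittig reaction of the non-stabilised ylide with the non-enolisable α-peroxy aldehyde forms C7=C8 (Z expected); addition to the aldehyde is faster than deprotonation at C2 of the β-peroxy ester.

Step 27
Reactants: 40 the 7Z,12Z-triene
Product: 41 methyl (2R)-2-[(3S,6R)-6-methyl-6-[8-[(2-methoxypropan-2-yl)peroxy]-4,8,12-trimethyltridec-11-en-1-yl]-1,2-dioxan-3-yl]propanoate (C10 and C14 as in the target)
Conditions: 2-nitrobenzenesulfonylhydrazide (excess, in portions), Et3N, CH2Cl2, rt; followed by NMR and stopped when the disubstituted alkenes are consumed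
Reagents that add atoms: none
Why: Diimide reduction: concerted syn transfer of hydrogen should reach the two strained Z-1,2-disubstituted alkenes well before the trisubstituted C17=C18 alkene and does not cleave O–O bonds.

Step 28
Reactants: 41 the C14 peroxyketal of the target
Product: 42 methyl (2R)-2-[(3S,6R)-6-[(4R,8R)-8-hydroperoxy-4,8,12-trimethyltridec-11-en-1-yl]-6-methyl-1,2-dioxan-3-yl]propanoate (target; 2R,3S,6R,10R,14R in chain numbering)
Conditions: AcOH/THF/H2O, rt
Reagents that add atoms: none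
Why: Mild acid hydrolysis of the peroxyketal releases the C14 hydroperoxide; ester, 1,2-dioxane and alkene are stable to aqueous acetic acid.

Compound list
1 | (S)-2-methylglycidol | OC[C@@]1(C)CO1 | starting material
2 | (R)-(2-methyloxiran-2-yl)methyl 4-methylbenzenesulfonate | Cc1ccc(cc1)S(=O)(=O)OC[C@@]1(C)CO1 | intermediate
3 | allylmagnesium bromide | C=CC[Mg]Br | starting material
4 | (R)-2-hydroxy-2-methylhex-5-en-1-yl 4-methylbenzenesulfonate | Cc1ccc(cc1)S(=O)(=O)OC[C@@](O)(C)CCC=C | intermediate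
5 | (R)-2-methyl-2-[(triethylsilyl)oxy]hex-5-en-1-yl 4-methylbenzenesulfonate | Cc1ccc(cc1)S(=O)(=O)OC[C@@](O[Si](CC)(CC)CC)(C)CCC=C | intermediate
6 | 1,2,4-trioxolane (ozonide) of 5, both epimers at the trioxolane carbon | Cc1ccc(cc1)S(=O)(=O)OC[C@@](O[Si](CC)(CC)CC)(C)CCC1OCOO1 | intermediate (not isolated)
7 | (R)-2-methyl-5-oxo-2-[(triethylsilyl)oxy]pentyl 4-methylbenzenesulfonate | Cc1ccc(cc1)S(=O)(=O)OC[C@@](O[Si](CC)(CC)CC)(C)CCC=O | intermediate
8 | (E)-but-2-ene | C/C=C/C | starting material
9 | (E)-crotylpotassium | C/C=C/C[K] | intermediate (not isolated)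
10 | (E)-crotylbis(isopinocampheyl)borane from (+)-α-pinene | C/C=C/CB([C@H]1[C@H](C)[C@H]2C[C@@H](C1)C2(C)C)[C@H]1[C@H](C)[C@H]2C[C@@H](C1)C2(C)C | intermediate (not isolated)
11 | (2R,5R,6S)-5-hydroxy-2,6-dimethyl-2-[(triethylsilyl)oxy]oct-7-en-1-yl 4-methylbenzenesulfonate | C=C[C@H](C)[C@H](O)CC[C@@](C)(O[Si](CC)(CC)CC)COS(=O)(=O)c1ccc(C)cc1 | intermediate
12 | 2,3-dimethylbut-2-ene | CC(C)=C(C)C | starting material
13 | 2-methoxypropan-2-yl hydroperoxide | COC(C)(C)OO | intermediate
14 | (2R,5R,6S)-2,6-dimethyl-2-[(triethylsilyl)oxy]-5-[(trifluoromethylsulfonyl)oxy]oct-7-en-1-yl 4-methylbenzenesulfonate | C=C[C@H](C)[C@H](OS(=O)(=O)C(F)(F)F)CC[C@@](C)(O[Si](CC)(CC)CC)COS(=O)(=O)c1ccc(C)cc1 | intermediate (not isolated)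
15 | (2R,5S,6S)-5-[(2-methoxypropan-2-yl)peroxy]-2,6-dimethyl-2-[(triethylsilyl)oxy]oct-7-en-1-yl 4-methylbenzenesulfonate | C=C[C@H](C)[C@@H](OOC(C)(C)OC)CC[C@@](C)(O[Si](CC)(CC)CC)COS(=O)(=O)c1ccc(C)cc1 | intermediate
16 | (2R,5S,6S)-5-hydroperoxy-2-hydroxy-2,6-dimethyloct-7-en-1-yl 4-methylbenzenesulfonate | C=C[C@H](C)[C@@H](OO)CC[C@@](C)(O)COS(=O)(=O)c1ccc(C)cc1 | intermediate
17 | (2R)-2-[(3S,4S)-3-hydroperoxy-4-methylhex-5-en-1-yl]-2-methyloxirane | C=C[C@H](C)[C@@H](OO)CC[C@]1(C)CO1 | intermediate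
18 | [(3S,6S)-6-[(2S)-but-3-en-2-yl]-3-methyl-1,2-dioxan-3-yl]methanol | C=C[C@H](C)[C@@H]1CC[C@@](C)(CO)OO1 | intermediate
19 | (2R)-2-[(3S,6S)-6-(hydroxymethyl)-6-methyl-1,2-dioxan-3-yl]propanal | O=C[C@H](C)[C@@H]1CC[C@@](C)(CO)OO1 | intermediate (not isolated)
20 | (2R)-2-[(3S,6S)-6-(hydroxymethyl)-6-methyl-1,2-dioxan-3-yl]propanoic acid | OC(=O)[C@H](C)[C@@H]1CC[C@@](C)(CO)OO1 | intermediate
21 | methyl (2R)-2-[(3S,6S)-6-(hydroxymethyl)-6-methyl-1,2-dioxan-3-yl]propanoate | COC(=O)[C@H](C)[C@@H]1CC[C@@](C)(CO)OO1 | intermediate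
22 | methyl (2R)-2-[(3S,6S)-6-formyl-6-methyl-1,2-dioxan-3-yl]propanoate | COC(=O)[C@H](C)[C@@H]1CC[C@@](C)(C=O)OO1 | intermediate
23 | 2-methylbut-2-ene | CC=C(C)C | starting material
24 | (R)-2-hydroxy-2,6-dimethylhept-5-en-1-yl 4-methylbenzenesulfonate | Cc1ccc(cc1)S(=O)(=O)OC[C@@](O)(C)CCC=C(C)C | intermediate
25 | (R)-2-methyl-2-(4-methylpent-3-en-1-yl)oxirane | CC(C)=CCC[C@]1(C)CO1 | intermediate
26 | hydrogen peroxide | OO | starting material
27 | (S)-2-hydroperoxy-2,6-dimethylhept-5-en-1-ol | OC[C@](C)(CCC=C(C)C)OO | intermediate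
28 | (S)-2-[(2-methoxypropan-2-yl)peroxy]-2,6-dimethylhept-5-en-1-ol | OC[C@](C)(CCC=C(C)C)OOC(C)(C)OC | intermediate
29 | (S)-2-[(2-methoxypropan-2-yl)peroxy]-2,6-dimethylhept-5-enal | O=C[C@](C)(CCC=C(C)C)OOC(C)(C)OC | intermediate
30 | (3R)-5-methoxy-3-methyl-5-oxopentanoic acid | COC(=O)C[C@H](C)CC(=O)O | starting material
31 | methyl (3R)-5-hydroxy-3-methylpentanoate | COC(=O)C[C@H](C)CCO | intermediate
32 | methyl (3S)-5-iodo-3-methylpentanoate | COC(=O)C[C@H](C)CCI | intermediate
33 | [(3S)-5-methoxy-3-methyl-5-oxopentyl]triphenylphosphonium iodide | COC(=O)C[C@H](C)CC[P+](c1ccccc1)(c1ccccc1)c1ccccc1.[I-] | intermediate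
34 | methyl (3S)-3-methyl-5-(triphenyl-λ5-phosphanylidene)pentanoate | COC(=O)C[C@H](C)CC=P(c1ccccc1)(c1ccccc1)c1ccccc1 | intermediate (not isolated)
35 | methyl (3R,5Z,7S)-7-[(2-methoxypropan-2-yl)peroxy]-3,7,11-trimethyldodeca-5,10-dienoate | COC(=O)C[C@H](C)C/C=C\[C@](C)(CCC=C(C)C)OOC(C)(C)OC | intermediate
36 | (3R,5Z,7S)-7-[(2-methoxypropan-2-yl)peroxy]-3,7,11-trimethyldodeca-5,10-dien-1-ol | OCC[C@H](C)C/C=C\[C@](C)(CCC=C(C)C)OOC(C)(C)OC | intermediate
37 | (3R,5Z,7S)-1-iodo-7-[(2-methoxypropan-2-yl)peroxy]-3,7,11-trimethyldodeca-5,10-diene | ICC[C@H](C)C/C=C\[C@](C)(CCC=C(C)C)OOC(C)(C)OC | intermediate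
38 | [(3R,5Z,7S)-7-[(2-methoxypropan-2-yl)peroxy]-3,7,11-trimethyldodeca-5,10-dien-1-yl]triphenylphosphonium iodide | [I-].c1ccccc1[P+](c1ccccc1)(c1ccccc1)CC[C@H](C)C/C=C\[C@](C)(CCC=C(C)C)OOC(C)(C)OC | intermediate
39 | [(3R,5Z,7S)-7-[(2-methoxypropan-2-yl)peroxy]-3,7,11-trimethyldodeca-5,10-dien-1-ylidene]triphenyl-λ5-phosphane | c1ccccc1P(c1ccccc1)(c1ccccc1)=CC[C@H](C)C/C=C\[C@](C)(CCC=C(C)C)OOC(C)(C)OC | intermediate (not isolated)
40 | methyl (2R)-2-[(3S,6S)-6-methyl-6-[(1Z,6Z)-8-[(2-methoxypropan-2-yl)peroxy]-4,8,12-trimethyltrideca-1,6,11-trien-1-yl]-1,2-dioxan-3-yl]propanoate, C10 and C14 as in the target | COC(=O)[C@H](C)[C@@H]1CC[C@@](C)(/C=C\C[C@H](C)C/C=C\[C@](C)(CCC=C(C)C)OOC(C)(C)OC)OO1 | intermediate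
41 | methyl (2R)-2-[(3S,6R)-6-methyl-6-[8-[(2-methoxypropan-2-yl)peroxy]-4,8,12-trimethyltridec-11-en-1-yl]-1,2-dioxan-3-yl]propanoate, C10 and C14 as in the target | COC(=O)[C@H](C)[C@@H]1CC[C@@](C)(CCC[C@H](C)CCC[C@](C)(CCC=C(C)C)OOC(C)(C)OC)OO1 | intermediate
42 | methyl (2R)-2-[(3S,6R)-6-[(4R,8R)-8-hydroperoxy-4,8,12-trimethyltridec-11-en-1-yl]-6-methyl-1,2-dioxan-3-yl]propanoate | COC(=O)[C@H](C)[C@@H]1CC[C@@](C)(CCC[C@H](C)CCC[C@](C)(CCC=C(C)C)OO)OO1 | target

Total step count: 28.
Longest linear sequence: 15 steps (1, 2, 3, 4, 5, 7, 8, 9, 10, 11, 12, 13, 26, 27, 28, from (S)-2-methylglycidol).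

Steps most likely to fail

Step 7. Substitution at the β-branched secondary carbon may lose to E2 elimination toward the allylic C2–H, or the C6 silyloxy oxygen may take part and lead to a tetrahydrofuran. The fallback drops the masked nucleophile and uses direct perhydrolysis of a less ionising sulfonate. Setting out from 11, MsCl/Et3N (CH2Cl2, 0 °C) would give the mesylate (2R,5R,6S)-5-[(methylsulfonyl)oxy]-2,6-dimethyl-2-[(triethylsilyl)oxy]oct-7-en-1-yl 4-methylbenzenesulfonate F1. The small, weakly basic hydroperoxide anion (50% H2O2, KOH, MeOH/THF, 0 °C) should displace the mesylate with inversion to give the free hydroperoxide (2R,5S,6S)-5-hydroperoxy-2,6-dimethyl-2-[(triethylsilyl)oxy]oct-7-en-1-yl 4-methylbenzenesulfonate F2. n-Bu4NF (THF, 0 °C) then removes the silyl group and the alkoxide closes the oxirane, which comes back to the route at 17.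

Step 10. The activated oxirane may ionise at C6 with loss of configuration, undergo a 1,2-hydride shift to an aldehyde, or be opened at C7. The fallback makes the two C–O bonds of the peroxide in the opposite order, both by known reactions. Setting out from 11, n-Bu4NF (THF, 0 °C) would give the epoxy alcohol (3R,4S)-4-methyl-1-[(2R)-2-methyloxiran-2-yl]hex-5-en-3-ol F3, and MsCl/Et3N its mesylate (3R,4S)-4-methyl-1-[(2R)-2-methyloxiran-2-yl]hex-5-en-3-yl methanesulfonate F4. Excess ethereal H2O2 with Yb(OTf)3, as in step 16, should open the oxirane at the tertiary carbon with inversion to (2S,5R,6S)-2-hydroperoxy-1-hydroxy-2,6-dimethyloct-7-en-5-yl methanesulfonate F5. KOt-Bu (THF, 0 °C) would then close the 1,2-dioxane by intramolecular SN2 displacement of the C3 mesylate with inversion, which comes back to the route at 18.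

Step 27. Hydrogen transfer may not discriminate well enough between the two hindered Z-alkenes and the trisubstituted C17=C18 alkene, giving over-reduction or incomplete reduction. The fallback removes the trisubstituted alkene before the reduction and rebuilds it afterwards. Setting out from 40, one equivalent of ozone (CH2Cl2/pyridine, −78 °C; Me2S) should cleave only the electron-rich isopropylidene alkene, the Z-alkenes being deactivated by their allylic peroxy oxygens. This gives the aldehyde methyl (2R)-2-[(3S,6S)-6-methyl-6-[(1Z,6Z)-8-[(2-methoxypropan-2-yl)peroxy]-4,8-dimethyl-11-oxoundeca-1,6-dien-1-yl]-1,2-dioxan-3-yl]propanoate F6. Diimide (conditions of step 27, now with nothing else to reduce) gives the saturated aldehyde methyl (2R)-2-[(3S,6R)-6-methyl-6-[8-[(2-methoxypropan-2-yl)peroxy]-4,8-dimethyl-11-oxoundecyl]-1,2-dioxan-3-yl]propanoate F7. A Wittig reaction with isopropylidenetriphenylphosphorane (from isopropyltriphenylphosphonium iodide and NaN(SiMe3)2, THF, −78 °C) restores C17=C18 and comes back to the route at 41.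

Further compounds
F1 | step 7 | (2R,5R,6S)-5-[(methylsulfonyl)oxy]-2,6-dimethyl-2-[(triethylsilyl)oxy]oct-7-en-1-yl 4-methylbenzenesulfonate | C=C[C@H](C)[C@H](OS(C)(=O)=O)CC[C@@](C)(O[Si](CC)(CC)CC)COS(=O)(=O)c1ccc(C)cc1
F2 | step 7 | (2R,5S,6S)-5-hydroperoxy-2,6-dimethyl-2-[(triethylsilyl)oxy]oct-7-en-1-yl 4-methylbenzenesulfonate | C=C[C@H](C)[C@@H](OO)CC[C@@](C)(O[Si](CC)(CC)CC)COS(=O)(=O)c1ccc(C)cc1
F3 | step 10 | (3R,4S)-4-methyl-1-[(2R)-2-methyloxiran-2-yl]hex-5-en-3-ol | C=C[C@H](C)[C@H](O)CC[C@]1(C)CO1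
F4 | step 10 | (3R,4S)-4-methyl-1-[(2R)-2-methyloxiran-2-yl]hex-5-en-3-yl methanesulfonate | C=C[C@H](C)[C@H](OS(C)(=O)=O)CC[C@]1(C)CO1
F5 | step 10 | (2S,5R,6S)-2-hydroperoxy-1-hydroxy-2,6-dimethyloct-7-en-5-yl methanesulfonate | C=C[C@H](C)[C@H](OS(C)(=O)=O)CC[C@@](C)(CO)OO
F6 | step 27 | methyl (2R)-2-[(3S,6S)-6-methyl-6-[(1Z,6Z)-8-[(2-methoxypropan-2-yl)peroxy]-4,8-dimethyl-11-oxoundeca-1,6-dien-1-yl]-1,2-dioxan-3-yl]propanoate | COC(=O)[C@H](C)[C@@H]1CC[C@@](C)(/C=C\C[C@H](C)C/C=C\[C@](C)(CCC=O)OOC(C)(C)OC)OO1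
F7 | step 27 | methyl (2R)-2-[(3S,6R)-6-methyl-6-[8-[(2-methoxypropan-2-yl)peroxy]-4,8-dimethyl-11-oxoundecyl]-1,2-dioxan-3-yl]propanoate | COC(=O)[C@H](C)[C@@H]1CC[C@@](C)(CCC[C@H](C)CCC[C@](C)(CCC=O)OOC(C)(C)OC)OO1
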